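**Retrosynthetic overview**

1. Germacrane numbering is used: ring C1–C10, C14 methyl on C10, C15 on C4, C11(=C13)–C12 on C7, lactone C12–O–C8. The target is the 8,12-olide with a free 6-OH and the hydroxytiglate on O15; acylation of O15 and silyl removal come last.
2. The strategy rests on C6: a free secondary carbinol that is allylic to the C4=C5 ring alkene. The ring bond C5–C6 and this hydroxyl are made together by adding a C5 alkenyl metal (from a C5 iodide) to a C6 aldehyde, which closes the ten-membered carbocycle (first ring).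
3. Open-chain precursor 27 is assembled from three bonds: C3–C4 with the C5 iodoalkene (copper-catalysed anti-carbomagnesiation of propargyl alcohol, iodine quench), C9–C10 (alkenyllithium opening of a C8–C9 epoxide), and C7–C11 (alkenyl Grignard/CuI opening of a Sharpless epoxy alcohol, which sets C7 and C8).
4. Ring order: carbocycle in step 16, then the γ-lactone (second ring) in step 19 by oxidation of the C8/C12 diol while O6 is silylated, so that only O8 can lactonise.

Key step: step 16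

Remark on the chemistry: the spatial arrangement at C7 and C8 is fixed in step 4 and is not touched afterwards; the CIP letters change along the route only because substituent priorities change. The C4=C5 alkene has C3 and C6 (or iodine) trans throughout, which reads Z by CIP because of the oxygen on C15. O8 is carried as a triethylsilyl ether and O6 is silylated after ring closure.

**Route**

Step 1
Reactants: 1 (Z)-but-2-ene-1,4-diol
Product: 2 (Z)-4-[(4-methoxybenzyl)oxy]but-2-en-1-ol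
Conditions: NaH (1 equiv), 4-methoxybenzyl chloride (1 equiv), TBAI (cat.), diol in excess, THF/DMF, 0 °C to rt
Reagents that add atoms: 4-methoxybenzyl chloride, COc1ccc(CCl)cc1
Why: Williamson monoetherification of the symmetric diol, with excess diol holding back the bis-ether.

Step 2
Reactants: 2 (Z)-4-[(4-methoxybenzyl)oxy]but-2-en-1-ol
Product: 3 [(2R,3S)-3-{[(4-methoxybenzyl)oxy]methyl}oxiran-2-yl]methanol
Conditions: Ti(OiPr)4 (0.2 equiv), D-(−)-diethyl tartrate (0.25 equiv), t-BuOOH, 4 Å sieves, CH2Cl2, −20 °C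
Reagents that add atoms: tert-butyl hydroperoxide, CC(C)(C)OO
Why: Sharpless asymmetric epoxidation of a (Z)-allylic alcohol; the D-tartrate ligand should deliver oxygen to the face that gives the (2R,3S) cis-epoxide, whose C3 becomes C8 of the target unchanged and whose C2 (C7) is inverted in step 4.

Step 3
Reactants: 4 2-bromoprop-2-en-1-ol
Product: 5 [(2-bromoprop-2-en-1-yl)oxy](tert-butyl)dimethylsilane
Conditions: TBSCl, imidazole, CH2Cl2, 0 °C to rt
Reagents that add atoms: tert-butyldimethylsilyl chloride, CC(C)(C)[Si](C)(C)Cl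
Why: Standard silylation of a primary allylic alcohol; the bulky silyl group also slows oxygen-to-carbon silyl shift in the derived alkenyllithium.

Step 4
Reactants: 3 [(2R,3S)-3-{[(4-methoxybenzyl)oxy]methyl}oxiran-2-yl]methanol; 5 [(2-bromoprop-2-en-1-yl)oxy](tert-butyl)dimethylsilane
Product: 8 (2S,3R)-2-{3-[(tert-butyldimethylsilyl)oxy]prop-1-en-2-yl}-4-[(4-methoxybenzyl)oxy]butane-1,3-diol, via alkenyllithium 6 (not isolated), via alkenylmagnesium bromide 7 (not isolated)
Conditions: 5 (3.2 equiv), t-BuLi (6.4 equiv), Et2O, −78 °C; MgBr2·OEt2, −78 to −40 °C; CuI (0.3 equiv), then 3, THF, −40 to −15 °C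
Reagents that add atoms: none
Why: Copper-catalysed alkenyl Grignard opening of a 2,3-epoxy alcohol; SN2 attack at C7 (the carbon next to the free carbinol, C8 being deactivated by the PMB-oxymethyl group) with inversion sets C7, leaves C8 untouched and so turns the cis-epoxide into the 7,8-syn diol.

Step 5
Reactants: 8 (2S,3R)-2-{3-[(tert-butyldimethylsilyl)oxy]prop-1-en-2-yl}-4-[(4-methoxybenzyl)oxy]butane-1,3-diol
Product: 9 (2R,3S)-3-{3-[(tert-butyldimethylsilyl)oxy]prop-1-en-2-yl}-1-[(4-methoxybenzyl)oxy]-4-[(triethylsilyl)oxy]butan-2-ol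
Conditions: TESCl (1.05 equiv), imidazole, CH2Cl2, −78 to −30 °C
Reagents that add atoms: chlorotriethylsilane, CC[Si](CC)(CC)Cl
Why: Selective silylation of the primary C6 hydroxyl over the hindered secondary C8 hydroxyl at low temperature.

Step 6
Reactants: 9 (2R,3S)-3-{3-[(tert-butyldimethylsilyl)oxy]prop-1-en-2-yl}-1-[(4-methoxybenzyl)oxy]-4-[(triethylsilyl)oxy]butan-2-ol
Product: 10 (2R,3S)-3-{3-[(tert-butyldimethylsilyl)oxy]prop-1-en-2-yl}-4-[(triethylsilyl)oxy]butane-1,2-diol
Conditions: DDQ (1.2 equiv), CH2Cl2/pH 7 buffer (10:1), 0 °C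
Reagents that add atoms: none
Why: Oxidative cleavage of the PMB ether with DDQ, run in buffered wet solvent so that water and not the neighbouring C8 hydroxyl traps the benzylic cation and the silyl ethers are kept.

Step 7
Reactants: 10 (2R,3S)-3-{3-[(tert-butyldimethylsilyl)oxy]prop-1-en-2-yl}-4-[(triethylsilyl)oxy]butane-1,2-diol
Product: 12 (2R)-2-[(2S)-3-{[(tert-butyldimethylsilyl)oxy]methyl}-1-[(triethylsilyl)oxy]but-3-en-2-yl]oxirane, via primary tosylate 11 (not isolated)
Conditions: TsCl (1.05 equiv), Et3N, Bu2SnO (0.02 equiv), CH2Cl2, 0 °C; then NaH, THF, 0 °C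
Reagents that add atoms: none
Why: Tin-catalysed selective sulfonylation of the primary C9 hydroxyl followed by intramolecular Williamson closure by O8, which forms the C8–C9 epoxide with retention at C8 because the C8–O bond is never broken.

Step 8
Reactants: 13 pent-3-yn-1-ol
Product: 14 5-chloropent-2-yne
Conditions: SOCl2, pyridine (1 equiv), Et2O, 0 °C to reflux
Reagents that add atoms: thionyl chloride, O=S(Cl)Cl
Why: Chlorodehydroxylation of a primary alcohol through its chlorosulfite; the chloride is inert to the organometallic chemistry of steps 9 and 10 and later serves as the Grignard precursor.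

Step 9
Reactants: 14 5-chloropent-2-yne
Product: 16 (2E)-5-chloro-2-iodopent-2-ene, via alkenylzirconocene chloride 15 (not isolated)
Conditions: Cp2Zr(H)Cl (2 equiv), THF, rt then 45 °C; I2, THF, 0 °C
Reagents that add atoms: iodine, II
Why: Schwartz hydrozirconation (syn addition) under equilibrating conditions places zirconium on the less hindered methyl-bearing carbon, and iodinolysis with retention gives the E-iodoalkene that carries C14, C10, C1, C2 and C3.

Step 10
Reactants: 12 (2R)-2-[(2S)-3-{[(tert-butyldimethylsilyl)oxy]methyl}-1-[(triethylsilyl)oxy]but-3-en-2-yl]oxirane; 16 (2E)-5-chloro-2-iodopent-2-ene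
Product: 18 (2S,3S,5E)-2-{3-[(tert-butyldimethylsilyl)oxy]prop-1-en-2-yl}-8-chloro-5-methyl-1-[(triethylsilyl)oxy]oct-5-en-3-ol, via alkenyllithium 17 (not isolated)
Conditions: 16 (1.6 equiv), t-BuLi (3.2 equiv), Et2O, −78 °C; then 12, BF3·OEt2 (1.6 equiv), −78 °C
Reagents that add atoms: none
Why: Iodine–lithium exchange with retention of alkene geometry, then BF3-assisted opening of the terminal epoxide at its CH2 carbon, forms C9–C10 and frees O8 without touching the C8 stereocentre; the primary chloride does not react at −78 °C.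

Step 11
Reactants: 18 (2S,3S,5E)-2-{3-[(tert-butyldimethylsilyl)oxy]prop-1-en-2-yl}-8-chloro-5-methyl-1-[(triethylsilyl)oxy]oct-5-en-3-ol
Product: 19 (2S,3S,5E)-8-chloro-5-methyl-2-{3-[(tert-butyldimethylsilyl)oxy]prop-1-en-2-yl}-1,3-bis[(triethylsilyl)oxy]oct-5-ene
Conditions: TESOTf, 2,6-lutidine, CH2Cl2, −78 °C
Reagents that add atoms: triethylsilyl trifluoromethanesulfonate, CC[Si](CC)(CC)OS(=O)(=O)C(F)(F)F
Why: Silylation of the hindered secondary C8 hydroxyl with the silyl triflate.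

Step 12
Reactants: 19 (2S,3S,5E)-8-chloro-5-methyl-2-{3-[(tert-butyldimethylsilyl)oxy]prop-1-en-2-yl}-1,3-bis[(triethylsilyl)oxy]oct-5-ene; 20 prop-2-yn-1-ol
Product: 24 (2Z,5E,8S,9S)-2-(iodomethylidene)-6-methyl-9-{3-[(tert-butyldimethylsilyl)oxy]prop-1-en-2-yl}-8,10-bis[(triethylsilyl)oxy]dec-5-en-1-ol, via alkylmagnesium chloride 21 (not isolated), via chloromagnesium propargyl alkoxide 22 (not isolated), via alkenylmagnesium chelate 23 (not isolated)
Conditions: 19, Mg (activated), THF, 55 °C; separately 20, i-PrMgCl (1.0 equiv), THF, −20 °C; combine, CuI (0.2 equiv), −20 °C to rt; I2, THF, −40 to 0 °C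
Reagents that add atoms: iodine, II
Why: Copper-catalysed anti-carbomagnesiation of a propargylic alkoxide (Duboudin reaction): the alkyl group adds to the internal alkyne carbon while magnesium is held at the terminus by the alkoxide, and iodinolysis with retention gives the iodoalkene with iodine cis to C15; the hydroxyl proton is removed beforehand with i-PrMgCl so that none of 21 is spent as base.

Step 13
Reactants: 24 (2Z,5E,8S,9S)-2-(iodomethylidene)-6-methyl-9-{3-[(tert-butyldimethylsilyl)oxy]prop-1-en-2-yl}-8,10-bis[(triethylsilyl)oxy]dec-5-en-1-ol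
Product: 25 O15-(4-methoxybenzyl) ether of 24 with unchanged (2Z,5E,8S,9S) configuration
Conditions: NaH, 4-methoxybenzyl chloride, TBAI (cat.), DMF, 0 °C to rt
Reagents that add atoms: 4-methoxybenzyl chloride, COc1ccc(CCl)cc1
Why: Williamson etherification of the primary allylic alcohol; the iodoalkene has no hydrogen on C4 and cannot eliminate.

Step 14
Reactants: 25 O15-(4-methoxybenzyl) ether of 24
Product: 26 (2S,3S,5E,9Z)-10-iodo-9-{[(4-methoxybenzyl)oxy]methyl}-5-methyl-2-{3-[(tert-butyldimethylsilyl)oxy]prop-1-en-2-yl}-3-[(triethylsilyl)oxy]deca-5,9-dien-1-ol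
Conditions: PPTS (0.1 equiv), MeOH/CH2Cl2 (1:3), −10 to 0 °C, stopped at full conversion of 25
Reagents that add atoms: none
Why: Acid-catalysed methanolysis removes the unhindered primary triethylsilyl ether at C6 faster than the secondary one at C8 and much faster than the tert-butyldimethylsilyl ether at C12.

Step 15
Reactants: 26 (2S,3S,5E,9Z)-10-iodo-9-{[(4-methoxybenzyl)oxy]methyl}-5-methyl-2-{3-[(tert-butyldimethylsilyl)oxy]prop-1-en-2-yl}-3-[(triethylsilyl)oxy]deca-5,9-dien-1-ol
Product: 27 (2R,3S,5E,9Z)-10-iodo-9-{[(4-methoxybenzyl)oxy]methyl}-5-methyl-2-{3-[(tert-butyldimethylsilyl)oxy]prop-1-en-2-yl}-3-[(triethylsilyl)oxy]deca-5,9-dienal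
Conditions: Dess–Martin periodinane, pyridine, CH2Cl2, 0 °C; used at once
Reagents that add atoms: none
Why: Dess–Martin oxidation under buffered, non-basic conditions gives the α-branched β,γ-unsaturated aldehyde without epimerising C7 or moving the C11=C13 alkene into conjugation.

Step 16
Reactants: 27 (2R,3S,5E,9Z)-10-iodo-9-{[(4-methoxybenzyl)oxy]methyl}-5-methyl-2-{3-[(tert-butyldimethylsilyl)oxy]prop-1-en-2-yl}-3-[(triethylsilyl)oxy]deca-5,9-dienal
Product: 29 (1(10)E,4Z,6R,7S,8S)-12-[(tert-butyldimethylsilyl)oxy]-15-[(4-methoxybenzyl)oxy]-8-[(triethylsilyl)oxy]germacra-1(10),4,11(13)-trien-6-ol, via alkenylchromium dichloride 28 (not isolated)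
Conditions: CrCl2 (10 equiv), NiCl2 (0.1 equiv), degassed DMSO/THF, rt, 27 added by syringe pump to about 2 mM
Reagents that add atoms: none
Why: Nozaki–Hiyama–Kishi reaction run intramolecularly: zerovalent nickel (formed from NiCl2 by divalent chromium) inserts into the C5–I bond with retention, the alkenyl group passes to trivalent chromium (28), and this weakly basic alkenylchromium adds to the C6 aldehyde, the chromium alkoxide making the closure irreversible. The closest known reaction type is the alkenyl iodide–aldehyde Nozaki–Hiyama–Kishi macrocyclisation used for medium and large carbocycles. The ten-membered ring closes by end-to-end C5–C6 bond formation, a 10-exo-trig addition to the carbonyl group with the oxygen left outside the ring. The new C6 stereocentre is controlled by C7: in the Felkin–Anh arrangement the C8 branch stands anti to the incoming C5 and the alkenyl metal passes the C7 hydrogen, which should give the 6,7-syn (6R) carbinol, helped by the folded conformer that the two preset trisubstituted alkenes impose. The step needs cyclisation over oligomerisation (secured by slow addition at high dilution), chemoselectivity for the aldehyde (silyl ethers, the PMB ether and the 1,1-disubstituted alkene are inert to the chromium reagent) and no loss of the C7 configuration (the medium is neither acidic nor basic, and O8 as its silyl ether is a poor leaving group).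

Step 17
Reactants: 29 (1(10)E,4Z,6R,7S,8S)-12-[(tert-butyldimethylsilyl)oxy]-15-[(4-methoxybenzyl)oxy]-8-[(triethylsilyl)oxy]germacra-1(10),4,11(13)-trien-6-ol
Product: 30 (1(10)E,4Z,6R,7R,8S)-6,12-bis[(tert-butyldimethylsilyl)oxy]-15-[(4-methoxybenzyl)oxy]-8-[(triethylsilyl)oxy]germacra-1(10),4,11(13)-triene
Conditions: TBSOTf, 2,6-lutidine, CH2Cl2, −78 to 0 °C
Reagents that add atoms: tert-butyldimethylsilyl trifluoromethanesulfonate, CC(C)(C)[Si](C)(C)OS(=O)(=O)C(F)(F)F
Why: Silylation of the new C6 carbinol, which is also γ to C12 and would otherwise compete with O8 in the lactonisation and with O15 in the acylation.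

Step 18
Reactants: 30 (1(10)E,4Z,6R,7R,8S)-6,12-bis[(tert-butyldimethylsilyl)oxy]-15-[(4-methoxybenzyl)oxy]-8-[(triethylsilyl)oxy]germacra-1(10),4,11(13)-triene
Product: 31 (1(10)E,4Z,6R,7R,8S)-6-[(tert-butyldimethylsilyl)oxy]-15-[(4-methoxybenzyl)oxy]germacra-1(10),4,11(13)-triene-8,12-diol
Conditions: HF·pyridine, pyridine, THF, 0 °C to rt
Reagents that add atoms: none
Why: Buffered fluoride desilylation distinguishes by silyl type and position: the secondary triethylsilyl ether (O8) and the primary allylic tert-butyldimethylsilyl ether (O12) are cleaved while the hindered secondary tert-butyldimethylsilyl ether at O6 should stay.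

Step 19
Reactants: 31 (1(10)E,4Z,6R,7R,8S)-6-[(tert-butyldimethylsilyl)oxy]-15-[(4-methoxybenzyl)oxy]germacra-1(10),4,11(13)-triene-8,12-diol
Product: 34 (1(10)E,4Z,6R,7R,8S)-6-[(tert-butyldimethylsilyl)oxy]-15-[(4-methoxybenzyl)oxy]germacra-1(10),4,11(13)-trien-12,8-olide, via hydroxy enal 32 (not isolated), via lactol 33 (not isolated)
Conditions: TEMPO (0.2 equiv), PhI(OAc)2 (3 equiv), CH2Cl2, rt
Reagents that add atoms: none
Why: TEMPO/PhI(OAc)2 oxidative lactonisation of a 1,4-diol: the primary allylic C12 alcohol is oxidised first, the enal is trapped by O8 as the five-membered lactol and this is oxidised to the α-methylene γ-lactone, with no change at any stereocentre.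

Step 20
Reactants: 34 (1(10)E,4Z,6R,7R,8S)-6-[(tert-butyldimethylsilyl)oxy]-15-[(4-methoxybenzyl)oxy]germacra-1(10),4,11(13)-trien-12,8-olide
Product: 35 (1(10)E,4Z,6R,7R,8S)-6-[(tert-butyldimethylsilyl)oxy]-15-hydroxygermacra-1(10),4,11(13)-trien-12,8-olide
Conditions: DDQ, CH2Cl2/pH 7 buffer, 0 °C
Reagents that add atoms: none
Why: Oxidative PMB ether cleavage with DDQ, which leaves the silyl ether, the methylene lactone and the trisubstituted alkenes alone and frees O15 as the only hydroxyl.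

Step 21
Reactants: 36 [(tert-butyldimethylsilyl)oxy]acetaldehyde; 37 ethyl 2-(triphenylphosphoranylidene)propanoate
Product: 38 ethyl (2E)-4-[(tert-butyldimethylsilyl)oxy]-2-methylbut-2-enoate
Conditions: CH2Cl2, rt
Reagents that add atoms: none
Why: Wittig olefination with a stabilised ylide, which gives the E-configured α-methyl enoate.

Step 22
Reactants: 38 ethyl (2E)-4-[(tert-butyldimethylsilyl)oxy]-2-methylbut-2-enoate
Product: 39 (2E)-4-[(tert-butyldimethylsilyl)oxy]-2-methylbut-2-enoic acid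
Conditions: LiOH, THF/MeOH/H2O, rt; cold 1 M HCl to pH 4
Reagents that add atoms: lithium hydroxide, [Li+].[OH-]
Why: Ester saponification; the primary silyl ether tolerates aqueous LiOH and a brief cold acidification.

Step 23
Reactants: 35 (1(10)E,4Z,6R,7R,8S)-6-[(tert-butyldimethylsilyl)oxy]-15-hydroxygermacra-1(10),4,11(13)-trien-12,8-olide; 39 (2E)-4-[(tert-butyldimethylsilyl)oxy]-2-methylbut-2-enoic acid
Product: 40 (1(10)E,4Z,6R,7R,8S)-6-[(tert-butyldimethylsilyl)oxy]-15-({(2E)-4-[(tert-butyldimethylsilyl)oxy]-2-methylbut-2-enoyl}oxy)germacra-1(10),4,11(13)-trien-12,8-olide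
Conditions: DCC, DMAP (cat.), CH2Cl2, 0 °C to rt
Reagents that add atoms: none
Why: Steglich esterification of the only free hydroxyl (primary, allylic O15), so no site selectivity is needed.

Step 24
Reactants: 40 (1(10)E,4Z,6R,7R,8S)-6-[(tert-butyldimethylsilyl)oxy]-15-({(2E)-4-[(tert-butyldimethylsilyl)oxy]-2-methylbut-2-enoyl}oxy)germacra-1(10),4,11(13)-trien-12,8-olide
Product: 41 (1(10)E,4Z,6R,7S,8S)-6-hydroxy-15-{[(2E)-4-hydroxy-2-methylbut-2-enoyl]oxy}germacra-1(10),4,11(13)-trien-12,8-olide (CNP0326626.1)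
Conditions: HF·pyridine, pyridine, THF, 0 °C to rt
Reagents that add atoms: none
Why: Buffered fluoride desilylation removes both remaining silyl ethers without base, so the methylene lactone and the ester are not attacked and no acyl shift is promoted.

**Compound list**

1 | (Z)-but-2-ene-1,4-diol | OC/C=C\CO | starting material
2 | (Z)-4-[(4-methoxybenzyl)oxy]but-2-en-1-ol | OC/C=C\COCc1ccc(OC)cc1 | intermediate
3 | [(2R,3S)-3-{[(4-methoxybenzyl)oxy]methyl}oxiran-2-yl]methanol (cis; oxirane C2 = C7, C3 = C8) | OC[C@H]1O[C@H]1COCc1ccc(OC)cc1 | intermediate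
4 | 2-bromoprop-2-en-1-ol | OCC(Br)=C | starting material
5 | [(2-bromoprop-2-en-1-yl)oxy](tert-butyl)dimethylsilane | C=C(Br)CO[Si](C)(C)C(C)(C)C | intermediate
6 | {3-[(tert-butyldimethylsilyl)oxy]prop-1-en-2-yl}lithium | [Li]C(=C)CO[Si](C)(C)C(C)(C)C | intermediate
7 | {3-[(tert-butyldimethylsilyl)oxy]prop-1-en-2-yl}magnesium bromide | Br[Mg]C(=C)CO[Si](C)(C)C(C)(C)C | intermediate
8 | (2S,3R)-2-{3-[(tert-butyldimethylsilyl)oxy]prop-1-en-2-yl}-4-[(4-methoxybenzyl)oxy]butane-1,3-diol (C1–C4 = C6–C9) | OC[C@H](C(=C)CO[Si](C)(C)C(C)(C)C)[C@@H](O)COCc1ccc(OC)cc1 | intermediate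
9 | (2R,3S)-3-{3-[(tert-butyldimethylsilyl)oxy]prop-1-en-2-yl}-1-[(4-methoxybenzyl)oxy]-4-[(triethylsilyl)oxy]butan-2-ol | CC[Si](CC)(CC)OC[C@H](C(=C)CO[Si](C)(C)C(C)(C)C)[C@@H](O)COCc1ccc(OC)cc1 | intermediate
10 | (2R,3S)-3-{3-[(tert-butyldimethylsilyl)oxy]prop-1-en-2-yl}-4-[(triethylsilyl)oxy]butane-1,2-diol | CC[Si](CC)(CC)OC[C@H](C(=C)CO[Si](C)(C)C(C)(C)C)[C@@H](O)CO | intermediate
11 | (2R,3S)-2-hydroxy-3-{3-[(tert-butyldimethylsilyl)oxy]prop-1-en-2-yl}-4-[(triethylsilyl)oxy]butyl 4-methylbenzenesulfonate | CC[Si](CC)(CC)OC[C@H](C(=C)CO[Si](C)(C)C(C)(C)C)[C@@H](O)COS(=O)(=O)c1ccc(C)cc1 | intermediate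
12 | (2R)-2-[(2S)-3-{[(tert-butyldimethylsilyl)oxy]methyl}-1-[(triethylsilyl)oxy]but-3-en-2-yl]oxirane | CC[Si](CC)(CC)OC[C@H](C(=C)CO[Si](C)(C)C(C)(C)C)[C@@H]1CO1 | intermediate
13 | pent-3-yn-1-ol | CC#CCCO | starting material
14 | 5-chloropent-2-yne | CC#CCCCl | intermediate
15 | chloro[(2E)-5-chloropent-2-en-2-yl]bis(cyclopentadienyl)zirconium | ClCC/C=C(\C)[Zr](Cl)(C1C=CC=C1)C1C=CC=C1 | intermediate
16 | (2E)-5-chloro-2-iodopent-2-ene | ClCC/C=C(\C)I | intermediate
17 | [(2Z)-5-chloropent-2-en-2-yl]lithium (lithium in the place of iodine, geometry retained) | ClCC/C=C(\C)[Li] | intermediate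
18 | (2S,3S,5E)-2-{3-[(tert-butyldimethylsilyl)oxy]prop-1-en-2-yl}-8-chloro-5-methyl-1-[(triethylsilyl)oxy]oct-5-en-3-ol | CC[Si](CC)(CC)OC[C@H](C(=C)CO[Si](C)(C)C(C)(C)C)[C@@H](O)C/C(C)=C/CCCl | intermediate
19 | (2S,3S,5E)-8-chloro-5-methyl-2-{3-[(tert-butyldimethylsilyl)oxy]prop-1-en-2-yl}-1,3-bis[(triethylsilyl)oxy]oct-5-ene | CC[Si](CC)(CC)OC[C@H](C(=C)CO[Si](C)(C)C(C)(C)C)[C@@H](O[Si](CC)(CC)CC)C/C(C)=C/CCCl | intermediate
20 | prop-2-yn-1-ol (propargyl alcohol) | C#CCO | starting material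
21 | chloro[(3E,6S,7S)-4-methyl-7-{3-[(tert-butyldimethylsilyl)oxy]prop-1-en-2-yl}-6,8-bis[(triethylsilyl)oxy]oct-3-en-1-yl]magnesium | CC[Si](CC)(CC)OC[C@H](C(=C)CO[Si](C)(C)C(C)(C)C)[C@@H](O[Si](CC)(CC)CC)C/C(C)=C/CCC[Mg]Cl | intermediate
22 | chloromagnesium prop-2-yn-1-olate | C#CCO[Mg]Cl | intermediate
23 | bis(chloromagnesium) derivative of 24: C5–MgCl in the place of C5–I (Z, magnesium cis to C15) and O15–MgCl | CC[Si](CC)(CC)OC[C@H](C(=C)CO[Si](C)(C)C(C)(C)C)[C@@H](O[Si](CC)(CC)CC)C/C(C)=C/CC/C(CO[Mg]Cl)=C/[Mg]Cl | intermediate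
24 | (2Z,5E,8S,9S)-2-(iodomethylidene)-6-methyl-9-{3-[(tert-butyldimethylsilyl)oxy]prop-1-en-2-yl}-8,10-bis[(triethylsilyl)oxy]dec-5-en-1-ol | CC[Si](CC)(CC)OC[C@H](C(=C)CO[Si](C)(C)C(C)(C)C)[C@@H](O[Si](CC)(CC)CC)C/C(C)=C/CC/C(CO)=C/I | intermediate
25 | 4-methoxybenzyl ether of 24 at O15, (2Z,5E,8S,9S) | CC[Si](CC)(CC)OC[C@H](C(=C)CO[Si](C)(C)C(C)(C)C)[C@@H](O[Si](CC)(CC)CC)C/C(C)=C/CC/C(COCc1ccc(OC)cc1)=C/I | intermediate
26 | (2S,3S,5E,9Z)-10-iodo-9-{[(4-methoxybenzyl)oxy]methyl}-5-methyl-2-{3-[(tert-butyldimethylsilyl)oxy]prop-1-en-2-yl}-3-[(triethylsilyl)oxy]deca-5,9-dien-1-ol | OC[C@H](C(=C)CO[Si](C)(C)C(C)(C)C)[C@@H](O[Si](CC)(CC)CC)C/C(C)=C/CC/C(COCc1ccc(OC)cc1)=C/I | intermediate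
27 | (2R,3S,5E,9Z)-10-iodo-9-{[(4-methoxybenzyl)oxy]methyl}-5-methyl-2-{3-[(tert-butyldimethylsilyl)oxy]prop-1-en-2-yl}-3-[(triethylsilyl)oxy]deca-5,9-dienal (key-step precursor) | O=C[C@H](C(=C)CO[Si](C)(C)C(C)(C)C)[C@@H](O[Si](CC)(CC)CC)C/C(C)=C/CC/C(COCc1ccc(OC)cc1)=C/I | intermediate
28 | alkenylchromium dichloride of 27 (C5–CrCl2 in the place of C5–I, geometry retained) | O=C[C@H](C(=C)CO[Si](C)(C)C(C)(C)C)[C@@H](O[Si](CC)(CC)CC)C/C(C)=C/CC/C(COCc1ccc(OC)cc1)=C/[Cr](Cl)Cl | intermediate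
29 | (1(10)E,4Z,6R,7S,8S)-12-[(tert-butyldimethylsilyl)oxy]-15-[(4-methoxybenzyl)oxy]-8-[(triethylsilyl)oxy]germacra-1(10),4,11(13)-trien-6-ol (key-step product) | CC[Si](CC)(CC)O[C@H]1C/C(C)=C/CC/C(COCc2ccc(OC)cc2)=C/[C@@H](O)[C@@H]1C(=C)CO[Si](C)(C)C(C)(C)C | intermediate
30 | (1(10)E,4Z,6R,7R,8S)-6,12-bis[(tert-butyldimethylsilyl)oxy]-15-[(4-methoxybenzyl)oxy]-8-[(triethylsilyl)oxy]germacra-1(10),4,11(13)-triene | CC[Si](CC)(CC)O[C@H]1C/C(C)=C/CC/C(COCc2ccc(OC)cc2)=C/[C@@H](O[Si](C)(C)C(C)(C)C)[C@@H]1C(=C)CO[Si](C)(C)C(C)(C)C | intermediate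
31 | (1(10)E,4Z,6R,7R,8S)-6-[(tert-butyldimethylsilyl)oxy]-15-[(4-methoxybenzyl)oxy]germacra-1(10),4,11(13)-triene-8,12-diol | O[C@H]1C/C(C)=C/CC/C(COCc2ccc(OC)cc2)=C/[C@@H](O[Si](C)(C)C(C)(C)C)[C@@H]1C(=C)CO | intermediate
32 | (1(10)E,4Z,6R,7R,8S)-6-[(tert-butyldimethylsilyl)oxy]-8-hydroxy-15-[(4-methoxybenzyl)oxy]germacra-1(10),4,11(13)-trien-12-al | O[C@H]1C/C(C)=C/CC/C(COCc2ccc(OC)cc2)=C/[C@@H](O[Si](C)(C)C(C)(C)C)[C@@H]1C(=C)C=O | intermediate
33 | 12-hydroxy-8,12-epoxy lactol of 32 (6R,7R,8S; mixture at C12) | C=C1C(O)O[C@H]2C/C(C)=C/CC/C(COCc3ccc(OC)cc3)=C/[C@@H](O[Si](C)(C)C(C)(C)C)[C@H]12 | intermediate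
34 | (1(10)E,4Z,6R,7R,8S)-6-[(tert-butyldimethylsilyl)oxy]-15-[(4-methoxybenzyl)oxy]germacra-1(10),4,11(13)-trien-12,8-olide | C=C1C(=O)O[C@H]2C/C(C)=C/CC/C(COCc3ccc(OC)cc3)=C/[C@@H](O[Si](C)(C)C(C)(C)C)[C@H]12 | intermediate
35 | (1(10)E,4Z,6R,7R,8S)-6-[(tert-butyldimethylsilyl)oxy]-15-hydroxygermacra-1(10),4,11(13)-trien-12,8-olide | C=C1C(=O)O[C@H]2C/C(C)=C/CC/C(CO)=C/[C@@H](O[Si](C)(C)C(C)(C)C)[C@H]12 | intermediate
36 | [(tert-butyldimethylsilyl)oxy]acetaldehyde | O=CCO[Si](C)(C)C(C)(C)C | starting material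
37 | ethyl 2-(triphenylphosphoranylidene)propanoate | CCOC(=O)C(C)=P(c1ccccc1)(c1ccccc1)c1ccccc1 | starting material
38 | ethyl (2E)-4-[(tert-butyldimethylsilyl)oxy]-2-methylbut-2-enoate | CCOC(=O)/C(C)=C/CO[Si](C)(C)C(C)(C)C | intermediate
39 | (2E)-4-[(tert-butyldimethylsilyl)oxy]-2-methylbut-2-enoic acid | OC(=O)/C(C)=C/CO[Si](C)(C)C(C)(C)C | intermediate
40 | (1(10)E,4Z,6R,7R,8S)-6-[(tert-butyldimethylsilyl)oxy]-15-({(2E)-4-[(tert-butyldimethylsilyl)oxy]-2-methylbut-2-enoyl}oxy)germacra-1(10),4,11(13)-trien-12,8-olide | C=C1C(=O)O[C@H]2C/C(C)=C/CC/C(COC(=O)/C(C)=C/CO[Si](C)(C)C(C)(C)C)=C/[C@@H](O[Si](C)(C)C(C)(C)C)[C@H]12 | intermediate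
41 | (1(10)E,4Z,6R,7S,8S)-6-hydroxy-15-{[(2E)-4-hydroxy-2-methylbut-2-enoyl]oxy}germacra-1(10),4,11(13)-trien-12,8-olide (CNP0326626.1) | C=C1C(=O)O[C@H]2C/C(C)=C/CC/C(COC(=O)/C(C)=C/CO)=C/[C@@H](O)[C@H]12 | target

**Step count**

Total: 24 steps. Longest linear sequence: 19 steps (1, 2, 4–7, 10–20, 23, 24).

**Steps most likely to fail**

Step 16. Two processes threaten it: intermolecular coupling in competition with the strained ten-membered closure, and attack on the wrong aldehyde face, because the Felkin preference set by C7 is not reinforced by 1,3-induction from the C8 silyloxy group. The fallback keeps the same ring closure but no longer relies on it for the C6 configuration. It sets out from aldehyde 27, which is cyclised as in step 16. The carbinol mixture, 29 together with its (6S,7S,8S) epimer F1, is oxidised with Dess–Martin periodinane (pyridine, CH2Cl2) to the ten-membered (7R,8S) C6 enone F2. The ketone is then reduced under reagent control by Corey–Bakshi–Shibata reduction (methyl oxazaborolidine, catecholborane, toluene, −78 °C), using the catalyst enantiomer that gives the 6R carbinol (the R catalyst if the C4=C5 arm acts as the large group). This returns to 29.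

Step 12. The advanced Grignard reagent may be lost by proton transfer from the acetylenic C–H of the alkoxide and by Wurtz coupling during magnesium insertion, so that little of it is carbometalated. The fallback builds the iodoalkene by olefination instead and uses the organometallic 1:1. It sets out from chloride 19, which is converted into Grignard reagent 21 as before. This is acylated with the Weinreb amide N-methoxy-2-[(4-methoxybenzyl)oxy]-N-methylacetamide F3 (from commercial 2-chloro-N-methoxy-N-methylacetamide and 4-methoxybenzyl alcohol, NaH, THF) to give the C4 ketone F4. Stork–Zhao olefination of F4 with Ph3P=CHI (from iodomethyltriphenylphosphonium iodide and NaHMDS, THF/DMPU, −78 °C) then installs the iodomethylidene group; the α-alkoxy substituent is expected to steer iodine cis to the PMB-oxymethyl arm, and any geometric isomer would be separated. This returns to 25, bypassing steps 12 and 13.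

Step 4. The nucleophile may attack C8 in competition with C7, and the lithium reagent 6 may undergo oxygen-to-carbon silyl shift before transmetalation. The fallback moves the regiocontrol to a carboxylate. It sets out from epoxy alcohol 3, which is oxidised (TEMPO, PhI(OAc)2, MeCN/H2O) to (2S,3S)-3-{[(4-methoxybenzyl)oxy]methyl}oxirane-2-carboxylic acid F5. Its lithium salt is opened at the α-carbon (C7, inversion) by the lithium dialkenylcuprate prepared from 6 and CuI, the known α-selective cuprate opening of 2,3-epoxy acids, to give (2R,3R)-3-hydroxy-4-[(4-methoxybenzyl)oxy]-2-{3-[(tert-butyldimethylsilyl)oxy]prop-1-en-2-yl}butanoic acid F6. Reduction of the acid with LiAlH4 (THF, 0 °C) returns to diol 8.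

**Further compounds**

F1 | step 16 | (1(10)E,4Z,6S,7S,8S)-12-[(tert-butyldimethylsilyl)oxy]-15-[(4-methoxybenzyl)oxy]-8-[(triethylsilyl)oxy]germacra-1(10),4,11(13)-trien-6-ol | CC[Si](CC)(CC)O[C@H]1C/C(C)=C/CC/C(COCc2ccc(OC)cc2)=C/[C@H](O)[C@@H]1C(=C)CO[Si](C)(C)C(C)(C)C
F2 | step 16 | (1(10)E,4Z,7R,8S)-12-[(tert-butyldimethylsilyl)oxy]-15-[(4-methoxybenzyl)oxy]-8-[(triethylsilyl)oxy]germacra-1(10),4,11(13)-trien-6-one | CC[Si](CC)(CC)O[C@H]1C/C(C)=C/CC/C(COCc2ccc(OC)cc2)=C/C(=O)[C@@H]1C(=C)CO[Si](C)(C)C(C)(C)C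
F3 | step 12 | N-methoxy-2-[(4-methoxybenzyl)oxy]-N-methylacetamide | CON(C)C(=O)COCc1ccc(OC)cc1
F4 | step 12 | (5E,8S,9S)-1-[(4-methoxybenzyl)oxy]-6-methyl-9-{3-[(tert-butyldimethylsilyl)oxy]prop-1-en-2-yl}-8,10-bis[(triethylsilyl)oxy]dec-5-en-2-one | CC[Si](CC)(CC)OC[C@H](C(=C)CO[Si](C)(C)C(C)(C)C)[C@@H](O[Si](CC)(CC)CC)C/C(C)=C/CCC(=O)COCc1ccc(OC)cc1
F5 | step 4 | (2S,3S)-3-{[(4-methoxybenzyl)oxy]methyl}oxirane-2-carboxylic acid (cis) | OC(=O)[C@H]1O[C@H]1COCc1ccc(OC)cc1
F6 | step 4 | (2R,3R)-3-hydroxy-4-[(4-methoxybenzyl)oxy]-2-{3-[(tert-butyldimethylsilyl)oxy]prop-1-en-2-yl}butanoic acid | OC(=O)[C@H](C(=C)CO[Si](C)(C)C(C)(C)C)[C@@H](O)COCc1ccc(OC)cc1
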